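**Assumption:** the target (5,7,4'-trihydroxy-3,6,8-trimethoxyflavone) has no stereocentre, so "single enantiomer" is read as the single achiral constitution given and no stereocontrol is needed.

**Retrosynthetic overview**
1. Target 16 ← 15 by hydrogenolysis of the 7-O- and 4'-O-benzyl ethers.
2. Pyranone ring of 15 (C3–C4 and O1–C2 bonds) ← salicylaldehyde 7 + aryl ynol ether 14 by a new Rh(III)-catalysed oxidative formyl C–H/O–H annulation. Because 7 is symmetrical, either OH closes to the same product and the other remains as the 5-OH.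
3. 7 ← syringol 1: O-benzylation, 3,5-dibromination, Br→OH via the bis-boronate, then formylation at the only free ring position.
4. 14 ← aryl bromide 8 + Weinreb amide 9 (α-methoxy ketone 12), then enol triflate formation and elimination.
5. Ring order: A ring (from 1) and B ring (from 8) are bought; the C ring is formed last, in step 8.

**Route**

Step 1
Reactants: 1 2,6-dimethoxyphenol (syringol)
Product: 2 2-(benzyloxy)-1,3-dimethoxybenzene
Conditions: BnBr, K2CO3, DMF, 60 °C
Reagents that add atoms: benzyl bromide, BrCc1ccccc1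
Why: Williamson ether synthesis on the phenoxide, which places the benzyl group on the oxygen that becomes the flavone 7-O.

Step 2
Reactants: 2 2-(benzyloxy)-1,3-dimethoxybenzene
Product: 3 3-(benzyloxy)-1,5-dibromo-2,4-dimethoxybenzene
Conditions: NBS (2.1 equiv), MeCN, 0 °C to rt, dark
Reagents that add atoms: N-bromosuccinimide, O=C1CCC(=O)N1Br
Why: Electrophilic aromatic bromination goes twice to the positions ortho to one OMe and para to the other, as in 1,2,3-trialkoxybenzenes, and leaves the C–H para to the twisted central OBn untouched.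

Step 3
Reactants: 3 3-(benzyloxy)-1,5-dibromo-2,4-dimethoxybenzene
Product: 4 2,2'-[5-(benzyloxy)-4,6-dimethoxy-1,3-phenylene]bis(4,4,5,5-tetramethyl-1,3,2-dioxaborolane)
Conditions: B2pin2 (2.6 equiv), Pd(dppf)Cl2 (6 mol %), KOAc, 1,4-dioxane, 90 °C
Reagents that add atoms: bis(pinacolato)diboron, CC1(C)OB(OC1(C)C)B1OC(C)(C)C(C)(C)O1
Why: Double Miyaura borylation of the two aryl bromides, each flanked by only one ortho substituent; the benzyl and methyl ethers are inert.

Step 4
Reactants: 4 2,2'-[5-(benzyloxy)-4,6-dimethoxy-1,3-phenylene]bis(4,4,5,5-tetramethyl-1,3,2-dioxaborolane)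
Product: 5 5-(benzyloxy)-4,6-dimethoxybenzene-1,3-diol
Conditions: 30% H2O2, 2 M NaOH, THF, 0 °C to rt, N2; then aq. HCl
Reagents that add atoms: hydrogen peroxide, OO
Why: Oxidation of the aryl boronates by hydroperoxide (boron-to-oxygen 1,2-aryl shift, then hydrolysis) gives the two phenols with retention of position.

Step 5
Reactants: 5 5-(benzyloxy)-4,6-dimethoxybenzene-1,3-diol
Product: 7 4-(benzyloxy)-2,6-dihydroxy-3,5-dimethoxybenzaldehyde, via iminium chloride 6 (not isolated)
Conditions: POCl3 (1.2 equiv), DMF (3 equiv), MeCN, 0 °C to rt; then H2O, 50 °C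
Reagents that add atoms: N,N-dimethylformamide, CN(C)C=O; water, O
Why: Vilsmeier–Haack formylation attacks the single free ring carbon, which is ortho to both OH groups and para to OBn (as in phloroglucinol formylation), and the iminium salt is hydrolysed on aqueous work-up.

Step 6
Reactants: 8 1-(benzyloxy)-4-bromobenzene; 9 N,2-dimethoxy-N-methylacetamide
Product: 12 1-[4-(benzyloxy)phenyl]-2-methoxyethan-1-one, via aryl Grignard reagent 10 (not isolated), via magnesium hemiaminal 11 (not isolated)
Conditions: Mg, cat. I2, THF, reflux; then 9, 0 °C; then 1 M HCl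
Reagents that add atoms: none
Why: Weinreb ketone synthesis, in which the chelated tetrahedral adduct prevents over-addition and releases the α-methoxy ketone only on acidic quench.

Step 7
Reactants: 12 1-[4-(benzyloxy)phenyl]-2-methoxyethan-1-one
Product: 14 1-(benzyloxy)-4-(methoxyethynyl)benzene, via enol triflate 13 (not isolated)
Conditions: LiHMDS (1.1 equiv), PhNTf2 (1.1 equiv), THF, −78 °C; then KOtBu (2.5 equiv), −78 to 0 °C; pH 7 buffer work-up, filtration through basic alumina
Reagents that add atoms: none
Why: The chelated (Z)-enolate is O-triflated and the (Z)-enol triflate, which has its vinylic H anti to OTf, undergoes base-induced E2 elimination to the ynol ether (the known α-alkoxy ketone to alkynyl ether sequence).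

Step 8
Reactants: 7 4-(benzyloxy)-2,6-dihydroxy-3,5-dimethoxybenzaldehyde; 14 1-(benzyloxy)-4-(methoxyethynyl)benzene
Product: 15 7-(benzyloxy)-2-[4-(benzyloxy)phenyl]-5-hydroxy-3,6,8-trimethoxy-4H-chromen-4-one
Conditions: [Cp*Rh(MeCN)3](SbF6)2 (5 mol %), CsOPiv (20 mol %), Ag2CO3 (1.2 equiv), 4 Å MS, DCE, 60 °C; 14 (1.5 equiv) added over 4 h
Reagents that add atoms: none
Why: Proposed new method: a Cp*Rh(III)-catalysed oxidative formyl C–H/O–H annulation of a salicylaldehyde with an aryl ynol ether, not yet shown for ynol ethers or as a way to 3-alkoxyflavones; the phenoxide of 7 binds Rh(III) and carboxylate-assisted rhodation of the formyl C–H gives a five-membered O,C-acyl rhodacycle, the polarised alkyne MeO–C≡C–Ar then inserts with the acyl carbon bonding to the electrophilic O-bearing carbon (new C4–C3 bond) and Rh going to the nucleophilic aryl-bearing carbon (the same sense that puts aryl next to the metal with alkyl aryl alkynes), C–O reductive elimination closes the pyranone (new O1–C2 bond) and Ag(I) reoxidises Rh(I); the two equivalent OH groups of 7 give one product and leave the hydrogen-bonded 5-OH, the methyl ynol ether has no β-hydrogen for retro-ene loss to a ketene, and the carbonate oxidant plus sieves keeps the medium free of the carboxylic acid and water that would hydrate 14; the closest known reaction type is the Rh-catalysed oxidative annulation of salicylaldehydes with internal diaryl or alkyl aryl alkynes to 2,3-disubstituted chromones.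

Step 9
Reactants: 15 7-(benzyloxy)-2-[4-(benzyloxy)phenyl]-5-hydroxy-3,6,8-trimethoxy-4H-chromen-4-one
Product: 16 5,7-dihydroxy-2-(4-hydroxyphenyl)-3,6,8-trimethoxy-4H-chromen-4-one
Conditions: H2 (1 atm), 10% Pd/C, THF/MeOH, rt
Reagents that add atoms: none
Why: Catalytic hydrogenolysis cleaves both aryl benzyl ethers, while the methyl ethers and the chromone C2=C3 bond are unaffected under these mild conditions.

**Compound list**

1 | 2,6-dimethoxyphenol (syringol) | COc1cccc(OC)c1O | starting material
2 | 2-(benzyloxy)-1,3-dimethoxybenzene | COc1cccc(OC)c1OCc1ccccc1 | intermediate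
3 | 3-(benzyloxy)-1,5-dibromo-2,4-dimethoxybenzene | COc1c(Br)cc(Br)c(OC)c1OCc1ccccc1 | intermediate
4 | 2,2'-[5-(benzyloxy)-4,6-dimethoxy-1,3-phenylene]bis(4,4,5,5-tetramethyl-1,3,2-dioxaborolane) | COc1c(B2OC(C)(C)C(C)(C)O2)cc(B2OC(C)(C)C(C)(C)O2)c(OC)c1OCc1ccccc1 | intermediate
5 | 5-(benzyloxy)-4,6-dimethoxybenzene-1,3-diol | Oc1cc(O)c(OC)c(OCc2ccccc2)c1OC | intermediate
6 | N-{[4-(benzyloxy)-2,6-dihydroxy-3,5-dimethoxyphenyl]methylidene}-N-methylmethanaminium chloride (not isolated) | C[N+](C)=Cc1c(O)c(OC)c(OCc2ccccc2)c(OC)c1O.[Cl-] | intermediate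
7 | 4-(benzyloxy)-2,6-dihydroxy-3,5-dimethoxybenzaldehyde | O=Cc1c(O)c(OC)c(OCc2ccccc2)c(OC)c1O | intermediate
8 | 1-(benzyloxy)-4-bromobenzene | Brc1ccc(OCc2ccccc2)cc1 | starting material
9 | N,2-dimethoxy-N-methylacetamide | COCC(=O)N(C)OC | starting material
10 | [4-(benzyloxy)phenyl]magnesium bromide (not isolated) | Br[Mg]c1ccc(OCc2ccccc2)cc1 | intermediate
11 | bromomagnesium 1-[4-(benzyloxy)phenyl]-2-methoxy-1-[methoxy(methyl)amino]ethan-1-olate, racemic (not isolated) | COCC(O[Mg]Br)(N(C)OC)c1ccc(OCc2ccccc2)cc1 | intermediate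
12 | 1-[4-(benzyloxy)phenyl]-2-methoxyethan-1-one | COCC(=O)c1ccc(OCc2ccccc2)cc1 | intermediate
13 | (Z)-1-[4-(benzyloxy)phenyl]-2-methoxyethenyl trifluoromethanesulfonate (not isolated) | CO/C=C(\OS(=O)(=O)C(F)(F)F)c1ccc(OCc2ccccc2)cc1 | intermediate
14 | 1-(benzyloxy)-4-(methoxyethynyl)benzene | COC#Cc1ccc(OCc2ccccc2)cc1 | intermediate
15 | 7-(benzyloxy)-2-[4-(benzyloxy)phenyl]-5-hydroxy-3,6,8-trimethoxy-4H-chromen-4-one | COc1c(OCc3ccccc3)c(OC)c2oc(-c3ccc(OCc4ccccc4)cc3)c(OC)c(=O)c2c1O | intermediate
16 | 5,7-dihydroxy-2-(4-hydroxyphenyl)-3,6,8-trimethoxy-4H-chromen-4-one | COc1c(O)c(OC)c2oc(-c3ccc(O)cc3)c(OC)c(=O)c2c1O | target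

**Totals**
Total step count: 9.
Longest linear sequence: 7 steps (steps 1, 2, 3, 4, 5, 8, 9); the ynol ether branch (steps 6, 7) joins at step 8.

**Three steps most likely to fail**

Step 8 (the proposed new annulation). Likely failures are reversed insertion (giving a 2-methoxyisoflavone), decarbonylation of the acyl rhodium species, hydration of 14 to the methyl arylacetate, and catalyst sequestration by the chelating product. The fallback is known chemistry, sets out from 5 and comes back at 15. Hoesch acylation of 5 with methoxyacetonitrile (ZnCl2, dry HCl, Et2O, 0 °C) gives 1-[4-(benzyloxy)-2,6-dihydroxy-3,5-dimethoxyphenyl]-2-methoxyethan-1-iminium chloride F1. Hot water hydrolyses it to 1-[4-(benzyloxy)-2,6-dihydroxy-3,5-dimethoxyphenyl]-2-methoxyethan-1-one F2. Allan–Robinson condensation of F2 with 4-(benzyloxy)benzoic anhydride F3 (prepared from commercial 4-(benzyloxy)benzoyl chloride and potassium 4-(benzyloxy)benzoate) and potassium 4-(benzyloxy)benzoate at 170–180 °C gives 7-(benzyloxy)-2-[4-(benzyloxy)phenyl]-3,6,8-trimethoxy-4-oxo-4H-chromen-5-yl 4-(benzyloxy)benzoate F4. Brief KOH in aqueous MeOH, then acidification, cleaves the 5-O-ester to give 15.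

Step 7 (formation and isolation of the acid-sensitive methyl ynol ether). Likely failures are sluggish elimination of the enol triflate or hydration of 14 during isolation. The fallback builds the C(sp)–C(aryl) bond by cross-coupling instead of elimination; it sets out from 8 and comes back at 14. Chloroacetaldehyde dimethyl acetal and LiNEt2 (3 equiv, THF, 0 °C) give lithium methoxyacetylide F5. ZnCl2 converts it to (methoxyethynyl)zinc chloride F6. Negishi coupling of F6 with 8 (Pd2(dba)3, XPhos, THF, 50 °C) gives 14 after a neutral work-up.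

Step 3 (double Miyaura borylation). Likely failures are protodebromination or an incomplete second borylation of the electron-rich dibromide. The fallback replaces the boron detour (steps 3 and 4) by a direct Pd-catalysed C–O coupling with hydroxide; it sets out from 3 and comes back at 5. Conditions are Pd2(dba)3, tBuXPhos, KOH, 1,4-dioxane/H2O, 100 °C, then aq. HCl; no new compound is made on the way (F0).

**Further compounds**

F1 | step 8 | 1-[4-(benzyloxy)-2,6-dihydroxy-3,5-dimethoxyphenyl]-2-methoxyethan-1-iminium chloride | COCC(=[NH2+])c1c(O)c(OC)c(OCc2ccccc2)c(OC)c1O.[Cl-]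
F2 | step 8 | 1-[4-(benzyloxy)-2,6-dihydroxy-3,5-dimethoxyphenyl]-2-methoxyethan-1-one | COCC(=O)c1c(O)c(OC)c(OCc2ccccc2)c(OC)c1O
F3 | step 8 | 4-(benzyloxy)benzoic anhydride | O=C(OC(=O)c1ccc(OCc2ccccc2)cc1)c1ccc(OCc2ccccc2)cc1
F4 | step 8 | 7-(benzyloxy)-2-[4-(benzyloxy)phenyl]-3,6,8-trimethoxy-4-oxo-4H-chromen-5-yl 4-(benzyloxy)benzoate | COc1c(OCc2ccccc2)c(OC)c2oc(-c3ccc(OCc4ccccc4)cc3)c(OC)c(=O)c2c1OC(=O)c1ccc(OCc2ccccc2)cc1
F5 | step 7 | lithium methoxyacetylide | [Li]C#COC
F6 | step 7 | (methoxyethynyl)zinc chloride | COC#C[Zn]Cl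
F0 | step 3 | none | none
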